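1. I followed the left-handed product's share of the two products together in alder, elm, larch, oak and cedar, each read at 2.5 min.

| setting | east | south-east | alder | elm | larch | oak | cedar |
|---|---|---|---|---|---|---|---|
| left-handed substrate | 2 mM | 1 mM | 2.0 mM | 2.0 mM | 2.0 mM | 2.0 mM | 2.0 mM |
| right-handed substrate | 2 mM | 1 mM | 2.0 mM | 2.0 mM | 2.0 mM | 2.0 mM | 2.0 mM |
| reagent | 4 mM | 4 mM | 4.00 mM | 8.00 mM | 20.0 mM | 40.0 mM | 80.0 mM |
| free catalyst | 150 µM | 100 µM | 100 µM | 100 µM | 100 µM | 100 µM | 100 µM |
| racemization catalyst | 2 µM | 2 µM | 2.0 µM | 2.0 µM | 2.0 µM | 2.0 µM | 2.0 µM |
| remark | run made earlier | run made earlier |  |  |  |  |  |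
| time |  |  | 2.5 min | 2.5 min | 2.5 min | 2.5 min | 2.5 min |

| run | time / s | left-handed product / % | right-handed product / % | left-handed substrate / % |
|---|---|---|---|---|
| east | 10.0 | 7.1 | 2.8 | 42.7 |
| east | 15.0 | 9.5 | 4.5 | 40.9 |
| east | 40.0 | 20.5 | 9.8 | 30.0 |
| east | 90.0 | 31.8 | 17.1 | 18.8 |
| south-east | 12.0 | 5.6 | 2.7 | 44.3 |
| south-east | 30.0 | 13.0 | 5.8 | 37.4 |
| south-east | 60.0 | 21.9 | 10.5 | 28.6 |
| south-east | 90.0 | 28.6 | 14.6 | 22.0 |

(readings scatter by 0.3 percentage points)

- share of left-handed product in all that became left-handed product or right-handed product for alder, elm, larch, oak, cedar, in this order
- the shape of the row from first to last (falls, then rises / rises all the way / hardly changes / falls all the way / rises, then falls)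

- free catalyst is single-handed; left-handed substrate and right-handed substrate are mirror images of each other, charged as a racemate, each of them at the stated concentration
- "hardly changes" means that all values lie within two and a half points (for a concentration: within two and a half percent of the largest)

2. I worked with the fraction left, not the fraction made. I divided each substrate by its own charge and took the right-handed substrate from the balance. The selectivity factor s, the logarithm of the fraction of left-handed substrate left over that of the right-handed substrate, read 2.24 at the last east reading and 2.27 at the last south-east reading.

3. The rule follows from s. Setting racemization aside and taking s as constant, if f is the fraction of right-handed substrate left, f raised to s is the fraction of left-handed substrate left. The share is then the left-handed substrate used over both substrates used. So the thing to watch is f.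

4. I took two extreme flasks. In a barely started flask, the amounts used stand in the ratio s, so the share is 69.1%. In a flask with both substrates used up, the equal charges give 50.0%. By this rule the row lay between them, with 69.1% above 50.0%, and moved toward the lower value as f shrank.

5. To place the flasks, I took the negative logarithm of f from the last south-east reading, a run with the same catalyst charge. I scaled it by [reagent] times time, taking [reagent] at its charge and treating the fall of each substrate as first order in that substrate, so that the different substrate charge dropped out. For alder this gave 0.604 and a share of 62.1%. For larch, with 3.02, the share was 51.2%. Since [reagent] falls during a run, I took these as rough estimates, probably on the low side.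

6. The forecast, which called this “a nearly plain kinetic resolution”, gave 64.5%, 59.6%, 52.4%, 50.6% and 50.3%, so the row falls all the way. Its alder value of 64.5% stood above my estimate of 62.1%, and its larch value of 52.4% stood above my 51.2%.

7. The flasks gave 64.8%, 59.5%, 51.8%, 50.2% and 50.1%, so the row falls all the way.

    reagent + free catalyst + left-handed substrate → free catalyst + left-handed product (k = 26000 /M²/s)
    reagent + free catalyst + right-handed substrate → free catalyst + right-handed product (k = 10800 /M²/s)
    left-handed substrate + racemization catalyst ⇌ right-handed substrate + racemization catalyst, rate k3*[racemization catalyst]*[left-handed substrate] forward; the back reaction follows from the equilibrium constant (k = 4000 /M/s)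
    2 racemization catalyst → spent catalyst A (k = 39000 /M/s)
    racemization catalyst ⇌ dormant form (K = 46.0, k = 0.0380 /s)
    reagent + racemization catalyst → spent catalyst B (k = 7.62 /M/s)

8. The hour of reading moved the share: alder, with its charge unchanged, gave 64.8% at 2.5 min and 55.5% at 25.0 min. With s, alder's 64% of right-handed substrate left gives 63.7% against 64.8%, and elm's 38% gives 58.8% against 59.5%. Alder's later 18.9% of its charge of right-handed substrate gives 54.6% against 55.5%.

The runs stem from a simulated flask for an exercise.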